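**Retrosynthetic overview**
1. Target 32 ⇐ desilylation of 31 ⇐ catalyst-controlled epoxidation of the ring alkene of 30 (last ring formed); the side-chain oxirane ⇐ invertive closure of a secondary mesylate by a tertiary alcohol.
2. Both angelates ⇐ one double mixed-anhydride acylation of diol 25; the carbinol between the fragments ⇐ oxidation then CBS reduction.
3. Carbon skeleton ⇐ Nozaki–Hiyama–Kishi coupling of ring alkenyl triflate 21 (fragment 2) with aldehyde 8 (fragment 1).
4. Fragment 1 ⇐ (S)-malic acid ⇐ fumaric acid by fumarase-catalysed hydration. Fragment 2 ⇐ organocatalytic Michael/aldol annulation of 9 + 10, then Rubottom oxidation and Luche reduction.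
5. Ring order: cyclohexene (step 7) → side-chain oxirane (step 21) → ring-fused oxirane (step 22). The lactone and dioxolanes of fragment 1 are temporary.

Assumption: both acyl groups are read from the SMILES as (Z)-2-methylbut-2-enoates (angelates). TBS = tert-butyldimethylsilyl, TES = triethylsilyl.

**Fragment 1 (side-chain aldehyde)**

Step 1
Reactants: 1 fumaric acid
Product: 2 (S)-malic acid
Conditions: fumarase (immobilised; a hydro-lyase), H2O, Ca(OH)2 (calcium fumarate slurry, pH 7.5), 30 °C; then H2SO4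
Reagents that add atoms: water, O
Why: Enzymatic asymmetric hydration by a lyase: fumarase adds water across the prochiral alkene to give only (S)-malate, and crystallisation of calcium malate pulls the equilibrium, so the first stereocentre (later the oxirane CH) is set catalytically.

Step 2
Reactants: 2 (S)-malic acid
Product: 3 2-[(4S)-2,2-dimethyl-5-oxo-1,3-dioxolan-4-yl]acetic acid
Conditions: 2,2-dimethoxypropane, p-TsOH (cat.), rt
Reagents that add atoms: 2,2-dimethoxypropane, COC(C)(C)OC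
Why: Acid-catalysed acetalisation closes the α-hydroxy acid to the five-membered dioxolanone in preference to the six-membered alternative, leaving the β-carboxyl free and the stereocentre untouched.

Step 3
Reactants: 3 dioxolanone acid
Product: 5 (3S)-3-hydroxyoxolan-2-one, via hydroxyethyl dioxolanone 4 (not isolated)
Conditions: BH3·SMe2, THF, 0 °C to rt; MeOH; then p-TsOH (cat.), CH2Cl2, rt
Reagents that add atoms: none
Why: Chemoselective borane reduction of the free carboxylic acid, then acid-catalysed translactonisation with loss of acetone, gives the γ-lactone without touching the stereocentre.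

Step 4
Reactants: 5 (3S)-3-hydroxyoxolan-2-one
Product: 6 (3S)-4-methylpentane-1,3,4-triol
Conditions: MeMgBr (4 equiv), THF, 0 °C to rt; aq. NH4Cl
Reagents that add atoms: methylmagnesium bromide, C[Mg]Br
Why: Double Grignard addition to the lactone carbonyl builds the gem-dimethyl tertiary carbinol; the stereocentre is not involved.

Step 5
Reactants: 6 triol
Product: 7 2-[(4S)-2,2,5,5-tetramethyl-1,3-dioxolan-4-yl]ethan-1-ol
Conditions: 2,2-dimethoxypropane, PPTS (cat.), CH2Cl2, rt
Reagents that add atoms: 2,2-dimethoxypropane, COC(C)(C)OC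
Why: Thermodynamically controlled acetonide formation (transketalisation) favours the five-membered dioxolane across the vicinal secondary/tertiary diol over the 1,3-dioxane, leaving the primary alcohol free.

Step 6
Reactants: 7 acetonide alcohol
Product: 8 2-[(4S)-2,2,5,5-tetramethyl-1,3-dioxolan-4-yl]acetaldehyde
Conditions: Dess–Martin periodinane, CH2Cl2, 0 °C to rt; used directly
Reagents that add atoms: none
Why: Dess–Martin oxidation gives the aldehyde under near-neutral conditions that avoid β-elimination of the β-alkoxy aldehyde.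

**Fragment 2 (ring alkenyl triflate)**

Step 7
Reactants: 9 ethyl (2E)-4-oxobut-2-enoate; 10 tert-butyl 3-oxopentanoate
Product: 12 ethyl (1S)-4-methyl-5-oxocyclohex-3-ene-1-carboxylate, via Michael adduct 11 (not isolated)
Conditions: (R)-2-{bis[3,5-bis(trifluoromethyl)phenyl](trimethylsilyloxy)methyl}pyrrolidine (10 mol %), PhCO2H (10 mol %), toluene, rt; then p-TsOH (20 mol %), 80 °C
Reagents that add atoms: none
Why: Organocatalytic iminium-ion Michael addition of the β-keto ester to the enal, on the face remote from the diaryl(silyloxy)methyl group, sets C1 (S); acid then triggers tert-butyl ester cleavage, decarboxylation and intramolecular aldol condensation (Robinson-type annulation).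

Step 8
Reactants: 12 enone ester
Product: 15 ethyl (1S,6R)-6-hydroxy-4-methyl-5-oxocyclohex-3-ene-1-carboxylate, via silyl dienol ether 13 (not isolated), via silyloxy ketone 14 (not isolated)
Conditions: LiN(iPr)2, THF, −78 °C, then TMSCl; mCPBA, CH2Cl2, −20 °C; citric acid, MeOH
Reagents that add atoms: mCPBA, OOC(=O)c1cccc(Cl)c1
Why: Rubottom oxidation: kinetic α′-deprotonation and silylation give the cross-conjugated silyl dienol ether, whose enol double bond is epoxidised anti to the neighbouring ester and rearranges to the α-silyloxy ketone, so the new hydroxyl is trans to the ester.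

Step 9
Reactants: 15 α′-hydroxy enone
Product: 16 ethyl (1S,6R)-6-[(tert-butyldimethylsilyl)oxy]-4-methyl-5-oxocyclohex-3-ene-1-carboxylate
Conditions: TBSCl, imidazole, DMF, rt
Reagents that add atoms: tert-butyldimethylsilyl chloride, CC(C)(C)[Si](C)(C)Cl
Why: Silylation of the secondary α-hydroxy ketone blocks α-ketol chemistry and carries this oxygen, the one that stays free in the target, to the last step.

Step 10
Reactants: 16 silyloxy enone
Product: 17 ethyl (1S,5R,6R)-6-[(tert-butyldimethylsilyl)oxy]-5-hydroxy-4-methylcyclohex-3-ene-1-carboxylate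
Conditions: NaBH4, CeCl3·7H2O, MeOH, −78 °C
Reagents that add atoms: none
Why: Luche reduction: 1,2-selective axial hydride delivery to the half-chair enone with both ring substituents equatorial gives the equatorial allylic alcohol, trans to the silyloxy group and cis to the ester (as carvone gives cis-carveol), and the ester is untouched.

Step 11
Reactants: 17 allylic alcohol
Product: 18 ethyl (1S,5R,6R)-6-[(tert-butyldimethylsilyl)oxy]-4-methyl-5-[(triethylsilyl)oxy]cyclohex-3-ene-1-carboxylate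
Conditions: TESCl, imidazole, DMAP (cat.), CH2Cl2, 0 °C to rt
Reagents that add atoms: triethylsilyl chloride, CC[Si](CC)(CC)Cl
Why: Silylation as the more labile TES ether gives two silyl ethers that can later be removed one at a time.

Step 12
Reactants: 18 bis-silyl ether ester
Product: 19 (1S,5R,6R)-6-[(tert-butyldimethylsilyl)oxy]-N-methoxy-N,4-dimethyl-5-[(triethylsilyl)oxy]cyclohex-3-ene-1-carboxamide
Conditions: MeNH(OMe)·HCl, iPrMgCl, THF, −20 to 0 °C
Reagents that add atoms: N,O-dimethylhydroxylamine hydrochloride, CNOC.Cl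
Why: Ester aminolysis by the magnesium amide (Weinreb amide synthesis) proceeds without enolisation, so the α-stereocentre and the β-silyloxy group are retained.

Step 13
Reactants: 19 Weinreb amide
Product: 20 1-[(1S,5R,6R)-6-[(tert-butyldimethylsilyl)oxy]-4-methyl-5-[(triethylsilyl)oxy]cyclohex-3-en-1-yl]ethan-1-one
Conditions: MeMgBr, THF, 0 °C; aq. NH4Cl
Reagents that add atoms: methylmagnesium bromide, C[Mg]Br
Why: Weinreb ketone synthesis: the Grignard reagent adds once because the chelated tetrahedral intermediate persists until work-up.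

Step 14
Reactants: 20 methyl ketone
Product: 21 1-[(1S,5R,6R)-6-[(tert-butyldimethylsilyl)oxy]-4-methyl-5-[(triethylsilyl)oxy]cyclohex-3-en-1-yl]ethenyl trifluoromethanesulfonate
Conditions: KN(SiMe3)2, THF, −78 °C; then PhNTf2
Reagents that add atoms: N-phenylbis(trifluoromethanesulfonimide), O=S(=O)(N(c1ccccc1)S(=O)(=O)C(F)(F)F)C(F)(F)F
Why: Kinetic deprotonation at the unhindered methyl group and O-sulfonylation of the enolate (enol triflate formation) give the 1,1-disubstituted alkenyl triflate without epimerising the ring methine.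

**Union and end game**

Step 15
Reactants: 21 alkenyl triflate; 8 aldehyde
Product: 22 (2RS)-3-[(1R,5R,6R)-6-[(tert-butyldimethylsilyl)oxy]-4-methyl-5-[(triethylsilyl)oxy]cyclohex-3-en-1-yl]-1-[(4S)-2,2,5,5-tetramethyl-1,3-dioxolan-4-yl]but-3-en-2-ol
Conditions: CrCl2 (4 equiv), NiCl2 (2 mol %), DMF, rt
Reagents that add atoms: none
Why: Nozaki–Hiyama–Kishi coupling: nickel-catalysed activation of the alkenyl triflate and transmetalation to chromium give an alkenylchromium species that adds only to the aldehyde; the carbinol centre forms as a mixture of epimers that the next two steps correct.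

Step 16
Reactants: 22 allylic alcohols
Product: 23 3-[(1R,5R,6R)-6-[(tert-butyldimethylsilyl)oxy]-4-methyl-5-[(triethylsilyl)oxy]cyclohex-3-en-1-yl]-1-[(4S)-2,2,5,5-tetramethyl-1,3-dioxolan-4-yl]but-3-en-2-one
Conditions: Dess–Martin periodinane, CH2Cl2, 0 °C; used at once
Reagents that add atoms: none
Why: Dess–Martin oxidation erases the unselective carbinol centre and gives the α-methylene ketone.

Step 17
Reactants: 23 enone
Product: 24 (2S)-3-[(1R,5R,6R)-6-[(tert-butyldimethylsilyl)oxy]-4-methyl-5-[(triethylsilyl)oxy]cyclohex-3-en-1-yl]-1-[(4S)-2,2,5,5-tetramethyl-1,3-dioxolan-4-yl]but-3-en-2-ol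
Conditions: (R)-Me-CBS oxazaborolidine (0.3 equiv), catecholborane, toluene, −78 °C
Reagents that add atoms: none
Why: Corey–Bakshi–Shibata reduction: the ketone binds the oxazaborolidine anti to the larger α-branched alkenyl group and hydride is delivered to one face, giving the (S)-carbinol under catalyst control, while catecholborane avoids alkene hydroboration.

Step 18
Reactants: 24 (2S)-alcohol
Product: 25 (2S)-3-[(1R,5R,6R)-6-[(tert-butyldimethylsilyl)oxy]-5-hydroxy-4-methylcyclohex-3-en-1-yl]-1-[(4S)-2,2,5,5-tetramethyl-1,3-dioxolan-4-yl]but-3-en-2-ol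
Conditions: HF·pyridine, pyridine, THF, 0 °C
Reagents that add atoms: none
Why: Selective desilylation: the TES ether is cleaved far faster than the hindered TBS ether under buffered HF·pyridine, which leaves the acetonide intact.

Step 19
Reactants: 25 diol; 26 angelic acid
Product: 27 bis-angelate of 25 (full name in the list)
Conditions: 26 (6 equiv), 2,4,6-trichlorobenzoyl chloride, Et3N, toluene, rt; then 25, 80 °C
Reagents that add atoms: none
Why: Yamaguchi-type mixed-anhydride esterification acylates both secondary allylic alcohols at the angeloyl carbonyl, and the absence of a nucleophilic catalyst avoids Z-to-E isomerisation to the tiglate.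

Step 20
Reactants: 27 bis-angelate acetonide
Product: 28 (3S,5S)-5,6-dihydroxy-6-methylhept-1-en-3-yl angelate carrying the ring at C2 (full name in the list)
Conditions: AcOH–H2O (4:1), 40 °C
Reagents that add atoms: none
Why: Acid-catalysed acetal hydrolysis removes the strained tetramethyldioxolane while the hindered TBS ether and the allylic esters survive.

Step 21
Reactants: 28 diol
Product: 30 side-chain (R)-oxirane TBS ether (full name in the list), via secondary mesylate 29 (not isolated)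
Conditions: MsCl, pyridine, CH2Cl2, 0 °C; then K2CO3, MeOH, 0 °C
Reagents that add atoms: none
Why: Selective sulfonylation of the secondary hydroxyl, then intramolecular Williamson-type SN2 closure by the tertiary alkoxide, inverts the carbinol carbon and gives the (R)-oxirane.

Step 22
Reactants: 30 ring alkene
Product: 31 TBS ether of the target (full name in the list)
Conditions: ent-Shi ketone (the L-fructose-derived enantiomer of 1,2:4,5-di-O-isopropylidene-β-D-erythro-2,3-hexodiulo-2,6-pyranose, 0.5 equiv), Oxone (2KHSO5·KHSO4·K2SO4), K2CO3, Bu4NHSO4, aq. Na2B4O7 buffer, MeCN–CH2(OMe)2, 0 °C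
Reagents that add atoms: potassium peroxymonosulfate, [K+].[O-]S(=O)(=O)OO
Why: Shi epoxidation: the dioxirane from the ent-ketone transfers oxygen through a spiro transition state to the trisubstituted ring alkene on the face trans to the allylic angelate, which is also the face this 6-acyloxy-1-methylcyclohexene prefers, and so sets both ring-oxirane stereocentres; the 1,1-disubstituted and angelate alkenes are poor substrates.

Step 23
Reactants: 31 silyl ether
Product: 32 target (CNP0296086.4)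
Conditions: Bu4NF, AcOH (1:1), THF, rt
Reagents that add atoms: none
Why: Fluoride-mediated desilylation buffered with acetic acid frees the ring hydroxyl without acyl migration or oxirane opening.

**Compound list**

1 | fumaric acid | OC(=O)/C=C/C(=O)O | starting material
2 | (S)-malic acid | O[C@@H](CC(=O)O)C(=O)O | intermediate
3 | 2-[(4S)-2,2-dimethyl-5-oxo-1,3-dioxolan-4-yl]acetic acid | OC(=O)C[C@@H]1OC(C)(C)OC1=O | intermediate
4 | (5S)-5-(2-hydroxyethyl)-2,2-dimethyl-1,3-dioxolan-4-one | OCC[C@@H]1OC(C)(C)OC1=O | intermediate (not isolated)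
5 | (3S)-3-hydroxyoxolan-2-one | O[C@H]1CCOC1=O | intermediate
6 | (3S)-4-methylpentane-1,3,4-triol | OCC[C@H](O)C(C)(C)O | intermediate
7 | 2-[(4S)-2,2,5,5-tetramethyl-1,3-dioxolan-4-yl]ethan-1-ol | OCC[C@@H]1OC(C)(C)OC1(C)C | intermediate
8 | 2-[(4S)-2,2,5,5-tetramethyl-1,3-dioxolan-4-yl]acetaldehyde | O=CC[C@@H]1OC(C)(C)OC1(C)C | intermediate
9 | ethyl (2E)-4-oxobut-2-enoate | CCOC(=O)/C=C/C=O | starting material
10 | tert-butyl 3-oxopentanoate | CCC(=O)CC(=O)OC(C)(C)C | starting material
11 | 1-tert-butyl 4-ethyl (3S)-3-(2-oxoethyl)-2-propanoylbutanedioate (C2 epimers) | CCOC(=O)[C@H](C(C(=O)CC)C(=O)OC(C)(C)C)CC=O | intermediate (not isolated)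
12 | ethyl (1S)-4-methyl-5-oxocyclohex-3-ene-1-carboxylate | CCOC(=O)[C@H]1CC=C(C)C(=O)C1 | intermediate
13 | ethyl (1S)-4-methyl-5-[(trimethylsilyl)oxy]cyclohexa-3,5-diene-1-carboxylate | CCOC(=O)[C@H]1CC=C(C)C(O[Si](C)(C)C)=C1 | intermediate (not isolated)
14 | ethyl (1S,6R)-4-methyl-5-oxo-6-[(trimethylsilyl)oxy]cyclohex-3-ene-1-carboxylate | CCOC(=O)[C@H]1CC=C(C)C(=O)[C@@H]1O[Si](C)(C)C | intermediate (not isolated)
15 | ethyl (1S,6R)-6-hydroxy-4-methyl-5-oxocyclohex-3-ene-1-carboxylate | CCOC(=O)[C@H]1CC=C(C)C(=O)[C@@H]1O | intermediate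
16 | ethyl (1S,6R)-6-[(tert-butyldimethylsilyl)oxy]-4-methyl-5-oxocyclohex-3-ene-1-carboxylate | CCOC(=O)[C@H]1CC=C(C)C(=O)[C@@H]1O[Si](C)(C)C(C)(C)C | intermediate
17 | ethyl (1S,5R,6R)-6-[(tert-butyldimethylsilyl)oxy]-5-hydroxy-4-methylcyclohex-3-ene-1-carboxylate | CCOC(=O)[C@H]1CC=C(C)[C@@H](O)[C@@H]1O[Si](C)(C)C(C)(C)C | intermediate
18 | ethyl (1S,5R,6R)-6-[(tert-butyldimethylsilyl)oxy]-4-methyl-5-[(triethylsilyl)oxy]cyclohex-3-ene-1-carboxylate | CCOC(=O)[C@H]1CC=C(C)[C@@H](O[Si](CC)(CC)CC)[C@@H]1O[Si](C)(C)C(C)(C)C | intermediate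
19 | (1S,5R,6R)-6-[(tert-butyldimethylsilyl)oxy]-N-methoxy-N,4-dimethyl-5-[(triethylsilyl)oxy]cyclohex-3-ene-1-carboxamide | CON(C)C(=O)[C@H]1CC=C(C)[C@@H](O[Si](CC)(CC)CC)[C@@H]1O[Si](C)(C)C(C)(C)C | intermediate
20 | 1-[(1S,5R,6R)-6-[(tert-butyldimethylsilyl)oxy]-4-methyl-5-[(triethylsilyl)oxy]cyclohex-3-en-1-yl]ethan-1-one | CC(=O)[C@H]1CC=C(C)[C@@H](O[Si](CC)(CC)CC)[C@@H]1O[Si](C)(C)C(C)(C)C | intermediate
21 | 1-[(1S,5R,6R)-6-[(tert-butyldimethylsilyl)oxy]-4-methyl-5-[(triethylsilyl)oxy]cyclohex-3-en-1-yl]ethenyl trifluoromethanesulfonate | C=C(OS(=O)(=O)C(F)(F)F)[C@H]1CC=C(C)[C@@H](O[Si](CC)(CC)CC)[C@@H]1O[Si](C)(C)C(C)(C)C | intermediate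
22 | (2RS)-3-[(1R,5R,6R)-6-[(tert-butyldimethylsilyl)oxy]-4-methyl-5-[(triethylsilyl)oxy]cyclohex-3-en-1-yl]-1-[(4S)-2,2,5,5-tetramethyl-1,3-dioxolan-4-yl]but-3-en-2-ol | C=C(C(O)C[C@@H]1OC(C)(C)OC1(C)C)[C@H]1CC=C(C)[C@@H](O[Si](CC)(CC)CC)[C@@H]1O[Si](C)(C)C(C)(C)C | intermediate
23 | 3-[(1R,5R,6R)-6-[(tert-butyldimethylsilyl)oxy]-4-methyl-5-[(triethylsilyl)oxy]cyclohex-3-en-1-yl]-1-[(4S)-2,2,5,5-tetramethyl-1,3-dioxolan-4-yl]but-3-en-2-one | C=C(C(=O)C[C@@H]1OC(C)(C)OC1(C)C)[C@H]1CC=C(C)[C@@H](O[Si](CC)(CC)CC)[C@@H]1O[Si](C)(C)C(C)(C)C | intermediate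
24 | (2S)-3-[(1R,5R,6R)-6-[(tert-butyldimethylsilyl)oxy]-4-methyl-5-[(triethylsilyl)oxy]cyclohex-3-en-1-yl]-1-[(4S)-2,2,5,5-tetramethyl-1,3-dioxolan-4-yl]but-3-en-2-ol | C=C([C@H](C[C@@H]1OC(C)(C)OC1(C)C)O)[C@H]1CC=C(C)[C@@H](O[Si](CC)(CC)CC)[C@@H]1O[Si](C)(C)C(C)(C)C | intermediate
25 | (2S)-3-[(1R,5R,6R)-6-[(tert-butyldimethylsilyl)oxy]-5-hydroxy-4-methylcyclohex-3-en-1-yl]-1-[(4S)-2,2,5,5-tetramethyl-1,3-dioxolan-4-yl]but-3-en-2-ol | C=C([C@H](C[C@@H]1OC(C)(C)OC1(C)C)O)[C@H]1CC=C(C)[C@@H](O)[C@@H]1O[Si](C)(C)C(C)(C)C | intermediate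
26 | angelic acid, (2Z)-2-methylbut-2-enoic acid | C/C=C(/C)C(=O)O | starting material
27 | (2S)-3-[(1R,5R,6R)-6-[(tert-butyldimethylsilyl)oxy]-4-methyl-5-{[(2Z)-2-methylbut-2-enoyl]oxy}cyclohex-3-en-1-yl]-1-[(4S)-2,2,5,5-tetramethyl-1,3-dioxolan-4-yl]but-3-en-2-yl (2Z)-2-methylbut-2-enoate | C=C([C@H](C[C@@H]1OC(C)(C)OC1(C)C)OC(=O)/C(C)=C\C)[C@H]1CC=C(C)[C@@H](OC(=O)/C(C)=C\C)[C@@H]1O[Si](C)(C)C(C)(C)C | intermediate
28 | (3S,5S)-2-[(1R,5R,6R)-6-[(tert-butyldimethylsilyl)oxy]-4-methyl-5-{[(2Z)-2-methylbut-2-enoyl]oxy}cyclohex-3-en-1-yl]-5,6-dihydroxy-6-methylhept-1-en-3-yl (2Z)-2-methylbut-2-enoate | C=C([C@H](C[C@H](O)C(C)(C)O)OC(=O)/C(C)=C\C)[C@H]1CC=C(C)[C@@H](OC(=O)/C(C)=C\C)[C@@H]1O[Si](C)(C)C(C)(C)C | intermediate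
29 | (3S,5S)-2-[(1R,5R,6R)-6-[(tert-butyldimethylsilyl)oxy]-4-methyl-5-{[(2Z)-2-methylbut-2-enoyl]oxy}cyclohex-3-en-1-yl]-6-hydroxy-5-[(methanesulfonyl)oxy]-6-methylhept-1-en-3-yl (2Z)-2-methylbut-2-enoate | C=C([C@H](C[C@H](OS(C)(=O)=O)C(C)(C)O)OC(=O)/C(C)=C\C)[C@H]1CC=C(C)[C@@H](OC(=O)/C(C)=C\C)[C@@H]1O[Si](C)(C)C(C)(C)C | intermediate (not isolated)
30 | (2S)-3-[(1R,5R,6R)-6-[(tert-butyldimethylsilyl)oxy]-4-methyl-5-{[(2Z)-2-methylbut-2-enoyl]oxy}cyclohex-3-en-1-yl]-1-[(2R)-3,3-dimethyloxiran-2-yl]but-3-en-2-yl (2Z)-2-methylbut-2-enoate | C=C([C@H](C[C@H]1OC1(C)C)OC(=O)/C(C)=C\C)[C@H]1CC=C(C)[C@@H](OC(=O)/C(C)=C\C)[C@@H]1O[Si](C)(C)C(C)(C)C | intermediate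
31 | (2S)-3-[(1S,2S,3R,4R,6S)-3-[(tert-butyldimethylsilyl)oxy]-1-methyl-2-{[(2Z)-2-methylbut-2-enoyl]oxy}-7-oxabicyclo[4.1.0]heptan-4-yl]-1-[(2R)-3,3-dimethyloxiran-2-yl]but-3-en-2-yl (2Z)-2-methylbut-2-enoate | C=C([C@H](C[C@H]1OC1(C)C)OC(=O)/C(C)=C\C)[C@H]1C[C@@H]2O[C@]2(C)[C@@H](OC(=O)/C(C)=C\C)[C@@H]1O[Si](C)(C)C(C)(C)C | intermediate
32 | (2S)-1-[(2R)-3,3-dimethyloxiran-2-yl]-3-[(1S,2S,3R,4R,6S)-3-hydroxy-1-methyl-2-{[(2Z)-2-methylbut-2-enoyl]oxy}-7-oxabicyclo[4.1.0]heptan-4-yl]but-3-en-2-yl (2Z)-2-methylbut-2-enoate | C=C([C@H](C[C@H]1OC1(C)C)OC(=O)/C(C)=C\C)[C@H]1C[C@@H]2O[C@]2(C)[C@@H](OC(=O)/C(C)=C\C)[C@@H]1O | target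

**Summary**

Total step count: 23. Longest linear sequence: 17 steps (steps 7 to 23); fragment 1 contributes 6 steps before the union.

Three steps most likely to fail, each with a fallback:

Step 7 (enantioselectivity and cyclisation with the ethyl ketone donor). The fallback sets out from 9 and comes back at 12. The same amine-catalysed Michael/aldol/decarboxylation is run with tert-butyl 3-oxobutanoate (CC(=O)CC(=O)OC(C)(C)C), the best-precedented donor. It passes through the acetyl Michael adduct F1 and gives ethyl (1S)-5-oxocyclohex-3-ene-1-carboxylate F2. α-Iodination (I2, pyridine, CH2Cl2) gives ethyl (1S)-4-iodo-5-oxocyclohex-3-ene-1-carboxylate F3. Suzuki–Miyaura methylation (MeB(OH)2, PdCl2(dppf), K3PO4, THF–H2O, 60 °C) then installs the ring methyl and returns to 12.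

Step 19 (double acylation of two hindered allylic alcohols without tiglate formation). The fallback sets out from 25 and comes back at 27. Esterification with 2-[bis(2,2,2-trifluoroethoxy)phosphoryl]propanoic acid (DCC, DMAP, CH2Cl2) gives the bis(phosphonopropanoate) F4. A double Still–Gennari olefination with acetaldehyde (KN(SiMe3)2, 18-crown-6, THF, −78 °C) builds both (Z)-2-methylbut-2-enoates on the substrate and returns to 27.

Step 22 (rate and face selectivity of the dioxirane on the deactivated ring alkene, competition from the exocyclic alkene). The fallback sets out from 30 and comes back at 32. Desilylation first (Bu4NF, AcOH, THF) gives the free homoallylic alcohol F5. Peracid epoxidation (mCPBA, NaHCO3, CH2Cl2, 0 °C) then works under substrate control: the electron-rich trisubstituted ring alkene is attacked anti to the allylic angelate with hydrogen-bond guidance from the free hydroxyl on the same lower face, arriving directly at 32.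

**Further compounds**

F1 | step 7 | 1-tert-butyl 4-ethyl (3S)-2-acetyl-3-(2-oxoethyl)butanedioate (C2 epimers, not isolated) | CCOC(=O)[C@H](C(C(C)=O)C(=O)OC(C)(C)C)CC=O
F2 | step 7 | ethyl (1S)-5-oxocyclohex-3-ene-1-carboxylate | CCOC(=O)[C@H]1CC=CC(=O)C1
F3 | step 7 | ethyl (1S)-4-iodo-5-oxocyclohex-3-ene-1-carboxylate | CCOC(=O)[C@H]1CC=C(I)C(=O)C1
F4 | step 19 | bis{2-[bis(2,2,2-trifluoroethoxy)phosphoryl]propanoate} of diol 25 (phosphonate carbons as epimer mixtures) | C=C([C@H](C[C@@H]1OC(C)(C)OC1(C)C)OC(=O)C(C)P(=O)(OCC(F)(F)F)OCC(F)(F)F)[C@H]1CC=C(C)[C@@H](OC(=O)C(C)P(=O)(OCC(F)(F)F)OCC(F)(F)F)[C@@H]1O[Si](C)(C)C(C)(C)C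
F5 | step 22 | (2S)-1-[(2R)-3,3-dimethyloxiran-2-yl]-3-[(1R,5R,6R)-6-hydroxy-4-methyl-5-{[(2Z)-2-methylbut-2-enoyl]oxy}cyclohex-3-en-1-yl]but-3-en-2-yl (2Z)-2-methylbut-2-enoate | C=C([C@H](C[C@H]1OC1(C)C)OC(=O)/C(C)=C\C)[C@H]1CC=C(C)[C@@H](OC(=O)/C(C)=C\C)[C@@H]1O
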